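**Retrosynthetic overview**
1. The plan rests on ring carbon C5 of the cyclopentenone, which sits between the C1 ketone and the C4 carbinol. A carboxyl placed on C5 serves first as the nucleophile that closes C1–C5 and then as the handle that brings bromine to C5 alone.
2. Target 20 ⇒ silyl ether 19 (HF·pyridine) ⇒ β-keto acid 17 (NBS, loss of CO2) ⇒ tert-butyl β-keto ester 16 (CF3CO2H).
3. 16 ⇒ Z-hexenedioate 13 by Dieckmann closure of C1–C5; this forms the only ring, the cyclopentenone.
4. 13 ⇒ cis-formyl enoate 9 + TBS ketene acetal 12 (asymmetric Mukaiyama aldol; C4 is set and its oxygen silylated in the same event).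
5. 9 ⇒ Z-enol triflate 8 ⇒ alkylated β-keto ester 7 ⇒ β-keto ester 4 + (Z)-pentenyl bromide 6; 4 ⇒ monomethyl azelate + Meldrum's acid.

Key step: step 9

Remark on numbering: ring atoms are C1 (C=O), C2 (pentenyl), C3 (ester chain), C4 (CHOH), C5 (CHBr); the target is (4R,5S) in this numbering, with OH and Br trans.
Remark on the aldol catalyst: its sense of induction on aldehyde 9 is not known in advance; the antipode that gives Si-face addition (C4 = S in 13) is assumed, to be confirmed by chiral-phase HPLC and by correlation with the final product.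

**Step 1**
Reactants: 1 monomethyl azelate; 2 Meldrum's acid
Product: 3 5-(1-hydroxy-9-methoxy-9-oxononylidene)-2,2-dimethyl-1,3-dioxane-4,6-dione
Conditions: DCC, DMAP, CH2Cl2, 0 °C → rt; filter; wash with aq. KHSO4
Reagents that add atoms: none
Why: Carbodiimide activation of the free acid and C-acylation of the highly acidic Meldrum's acid (the Meldrum's acid route to β-keto esters) should give the acyl derivative without touching the methyl ester.

**Step 2**
Reactants: 3 acyl Meldrum's acid
Product: 4 dimethyl 3-oxoundecanedioate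
Conditions: MeOH, reflux
Reagents that add atoms: methanol, CO
Why: Thermal fragmentation of the acyl Meldrum's acid to an acylketene with loss of acetone and CO2, followed by trapping with methanol, is the standard route to a β-keto methyl ester.

**Step 3**
Reactants: 5 (Z)-pent-2-en-1-ol
Product: 6 (Z)-1-bromopent-2-ene
Conditions: CBr4, PPh3, CH2Cl2, 0 °C
Reagents that add atoms: carbon tetrabromide, BrC(Br)(Br)Br
Why: The Appel reaction displaces the alkoxyphosphonium at the primary carbon by SN2 under neutral conditions, so the Z alkene should be kept and allylic transposition avoided.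

**Step 4**
Reactants: 4 dimethyl 3-oxoundecanedioate; 6 (Z)-1-bromopent-2-ene
Product: 7 dimethyl 3-oxo-2-[(2Z)-pent-2-en-1-yl]undecanedioate
Conditions: K2CO3, acetone, rt
Reagents that add atoms: none
Why: C-alkylation of the β-keto ester enolate by SN2 at the primary allylic bromide places the pentenyl group on the future C2 regiospecifically; the new centre is racemic and becomes sp2 in step 5.

**Step 5**
Reactants: 7 alkylated β-keto ester
Product: 8 dimethyl (2Z)-2-[(2Z)-pent-2-en-1-yl]-3-[(trifluoromethanesulfonyl)oxy]undec-2-enedioate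
Conditions: LiOSO2CF3, Et3N, CH2Cl2, 0 °C; Tf2O, −78 → 0 °C
Reagents that add atoms: triflic anhydride, O=S(=O)(OS(=O)(=O)C(F)(F)F)C(F)(F)F
Why: O-sulfonylation of the lithium-chelated enolate, in which the enolate oxygen and the ester carbonyl are held cis, should give the Z enol triflate with OTf and CO2Me on the same side (chelation-controlled enol triflate formation).

**Step 6**
Reactants: 8 Z-enol triflate
Product: 9 dimethyl (2Z)-3-formyl-2-[(2Z)-pent-2-en-1-yl]undec-2-enedioate
Conditions: CO (1 atm), Pd(PPh3)4 (5 mol%), LiCl, Bu3SnH (syringe pump), THF, 50 °C; product kept from light and used directly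
Reagents that add atoms: carbon monoxide, [C-]#[O+]
Why: Zerovalent palladium inserts into the C–OTf bond with retention of alkene geometry, CO insertion gives an acylpalladium, and hydride transfer from tin releases the aldehyde (Stille-type reductive carbonylation of a vinyl triflate); slow addition of the tin hydride suppresses direct hydrogenolysis.

**Step 7**
Reactants: 10 tert-butyl acetate
Product: 12 tert-butyl[(1-tert-butoxyethenyl)oxy]dimethylsilane, via lithium enolate of tert-butyl acetate 11 (not isolated)
Conditions: LiN(iPr)2, THF, −78 °C; TBSCl, DMPU, −78 °C → rt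
Reagents that add atoms: tert-butyldimethylsilyl chloride, CC(C)(C)[Si](C)(C)Cl
Why: Kinetic ester enolisation followed by O-silylation in the presence of a polar co-solvent is the standard preparation of a silyl ketene acetal.

**Step 8**
Reactants: 9 cis-formyl enoate; 12 TBS ketene acetal
Product: 13 6-tert-butyl 1-methyl (2Z,4S)-4-[(tert-butyldimethylsilyl)oxy]-3-(8-methoxy-8-oxooctyl)-2-[(2Z)-pent-2-en-1-yl]hex-2-enedioate
Conditions: 3,3'-bis[3,5-bis(trifluoromethyl)phenyl]-1,1'-binaphthyl-2,2'-disulfonimide (5 mol%, antipode as in the remark), Et2O, −78 °C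
Reagents that add atoms: none
Why: This is a catalytic asymmetric Mukaiyama aldol under silylium (chiral disulfonimide counter-anion) catalysis, known for enals with acetate-derived silyl ketene acetals; the chiral anion paired with the O-silylated aldehyde should direct 12 to the Si face and set C4 as S, and because the silyl group ends on the aldolate oxygen the C4 hydroxyl is never free to lactonise onto the cis C1 ester.

**Step 9**
Reactants: 13 Z-silyloxy hexenedioate
Product: 16 tert-butyl (1S,5S)-5-[(tert-butyldimethylsilyl)oxy]-4-(8-methoxy-8-oxooctyl)-2-oxo-3-[(2Z)-pent-2-en-1-yl]cyclopent-3-ene-1-carboxylate, via lithium ester enolate 14 (not isolated), via lithium keto ester enolate 15 (not isolated)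
Conditions: LiN(SiMe3)2 (2.2 equiv), THF (0.02 M), −78 → −30 °C; AcOH, −78 °C
Reagents that add atoms: none
Why: LiN(SiMe3)2 deprotonates C5 next to the tert-butyl ester (14), the enolate carbon adds to the C1 carbonyl of the conjugated methyl ester, methoxide leaves the tetrahedral intermediate, and the second equivalent of base turns the β-keto ester into its enolate 15, which makes the closure irreversible. This is a Dieckmann condensation, a reaction known for 3-silyloxy adipate-type diesters. The ring C1–C5 closes in the 5-exo-trig mode, the Z geometry of C2=C3 holding C1 and C5 on the same side of the alkene. C4 is not touched, and C5 is set under thermodynamic control on protonation, the keto tautomer placing the ester trans to the C4 silyloxy group. The step needs ring closure to outrun E1cB loss of the C4 silyloxide from 14 and reaction at the other esters; low temperature, high dilution, reversible low-level enolisation by the amide base and the pre-organised five-membered closure favour it, and the terminal methyl ester could only close an eleven-membered ring. Enolate 15 itself cannot eliminate, since that would give a cyclopentadienone.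

**Step 10**
Reactants: 16 tert-butyl β-keto ester
Product: 17 (1S,5S)-5-[(tert-butyldimethylsilyl)oxy]-4-(8-methoxy-8-oxooctyl)-2-oxo-3-[(2Z)-pent-2-en-1-yl]cyclopent-3-ene-1-carboxylic acid
Conditions: CF3CO2H/CH2Cl2 (1:4), 0 °C; evaporate cold with toluene; use at once
Reagents that add atoms: none
Why: Acidolysis of the tert-butyl ester through the tert-butyl cation should spare the methyl ester, the Z alkene and, on short cold exposure, the secondary silyl ether; any desilylated material converges on the target after step 12.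

**Step 11**
Reactants: 17 β-keto acid
Product: 19 methyl 8-[(4S,5R)-4-bromo-5-[(tert-butyldimethylsilyl)oxy]-3-oxo-2-[(2Z)-pent-2-en-1-yl]cyclopent-1-en-1-yl]octanoate, via bromo keto acid 18 (not isolated)
Conditions: NBS (1.0 equiv), 2,6-lutidine (1.1 equiv), CH2Cl2, −20 °C → rt
Reagents that add atoms: N-bromosuccinimide, O=C1CCC(=O)N1Br
Why: In this decarboxylative bromination of a β-keto acid, the enol of 17 is brominated at C5 (the only doubly activated carbon) anti to the silyloxy group, the α-bromo β-keto acid 18 loses CO2, and ketonisation of the resulting bromo enol in the lutidine/lutidinium buffer should equilibrate C5 to the trans bromide; exactly one equivalent of NBS leaves none for a second bromination or for the Z alkene.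

**Step 12**
Reactants: 19 bromo silyl ether
Product: 20 methyl 8-[(4S,5R)-4-bromo-5-hydroxy-3-oxo-2-[(2Z)-pent-2-en-1-yl]cyclopent-1-en-1-yl]octanoate (CNP0306311.1)
Conditions: HF·pyridine, THF, 0 °C → rt (polypropylene vessel)
Reagents that add atoms: none
Why: Fluoride-driven desilylation under acidic, non-basic conditions should free the C4 hydroxyl without epimerising C5 and without closing the trans bromohydrin to an epoxide, which base would cause.

**Compound list**
1 | monomethyl azelate (9-methoxy-9-oxononanoic acid) | COC(=O)CCCCCCCC(=O)O | starting material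
2 | Meldrum's acid | CC1(C)OC(=O)CC(=O)O1 | starting material
3 | 5-(1-hydroxy-9-methoxy-9-oxononylidene)-2,2-dimethyl-1,3-dioxane-4,6-dione | COC(=O)CCCCCCCC(O)=C1C(=O)OC(C)(C)OC1=O | intermediate
4 | dimethyl 3-oxoundecanedioate | COC(=O)CCCCCCCC(=O)CC(=O)OC | intermediate
5 | (Z)-pent-2-en-1-ol | CC/C=C\CO | starting material
6 | (Z)-1-bromopent-2-ene | CC/C=C\CBr | intermediate
7 | dimethyl 3-oxo-2-[(2Z)-pent-2-en-1-yl]undecanedioate (racemic at C2) | COC(=O)CCCCCCCC(=O)C(C/C=C\CC)C(=O)OC | intermediate
8 | dimethyl (2Z)-2-[(2Z)-pent-2-en-1-yl]-3-[(trifluoromethanesulfonyl)oxy]undec-2-enedioate | COC(=O)/C(C/C=C\CC)=C(\OS(=O)(=O)C(F)(F)F)CCCCCCCC(=O)OC | intermediate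
9 | dimethyl (2Z)-3-formyl-2-[(2Z)-pent-2-en-1-yl]undec-2-enedioate | COC(=O)/C(C/C=C\CC)=C(\C=O)CCCCCCCC(=O)OC | intermediate
10 | tert-butyl acetate | CC(=O)OC(C)(C)C | starting material
11 | lithium 1-tert-butoxyethen-1-olate (lithium enolate of tert-butyl acetate) | C=C(O[Li])OC(C)(C)C | intermediate
12 | tert-butyl[(1-tert-butoxyethenyl)oxy]dimethylsilane | C=C(O[Si](C)(C)C(C)(C)C)OC(C)(C)C | intermediate
13 | 6-tert-butyl 1-methyl (2Z,4S)-4-[(tert-butyldimethylsilyl)oxy]-3-(8-methoxy-8-oxooctyl)-2-[(2Z)-pent-2-en-1-yl]hex-2-enedioate | COC(=O)/C(C/C=C\CC)=C(\[C@@H](O[Si](C)(C)C(C)(C)C)CC(=O)OC(C)(C)C)CCCCCCCC(=O)OC | intermediate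
14 | lithium enolate of 13 at C5 (tert-butyl ester enolate) | COC(=O)/C(C/C=C\CC)=C(\[C@@H](O[Si](C)(C)C(C)(C)C)C=C(O[Li])OC(C)(C)C)CCCCCCCC(=O)OC | intermediate
15 | lithium enolate of keto ester 16 (C1–O–Li, C1=C5) | CC/C=C\CC1=C(CCCCCCCC(=O)OC)[C@@H](O[Si](C)(C)C(C)(C)C)C(C(=O)OC(C)(C)C)=C1O[Li] | intermediate
16 | tert-butyl (1S,5S)-5-[(tert-butyldimethylsilyl)oxy]-4-(8-methoxy-8-oxooctyl)-2-oxo-3-[(2Z)-pent-2-en-1-yl]cyclopent-3-ene-1-carboxylate | CC/C=C\CC1=C(CCCCCCCC(=O)OC)[C@@H](O[Si](C)(C)C(C)(C)C)[C@H](C(=O)OC(C)(C)C)C1=O | intermediate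
17 | (1S,5S)-5-[(tert-butyldimethylsilyl)oxy]-4-(8-methoxy-8-oxooctyl)-2-oxo-3-[(2Z)-pent-2-en-1-yl]cyclopent-3-ene-1-carboxylic acid | CC/C=C\CC1=C(CCCCCCCC(=O)OC)[C@@H](O[Si](C)(C)C(C)(C)C)[C@H](C(=O)O)C1=O | intermediate
18 | (1S,5R)-1-bromo-5-[(tert-butyldimethylsilyl)oxy]-4-(8-methoxy-8-oxooctyl)-2-oxo-3-[(2Z)-pent-2-en-1-yl]cyclopent-3-ene-1-carboxylic acid (Br anti to the silyloxy group) | CC/C=C\CC1=C(CCCCCCCC(=O)OC)[C@@H](O[Si](C)(C)C(C)(C)C)[C@](C(=O)O)(Br)C1=O | intermediate
19 | methyl 8-[(4S,5R)-4-bromo-5-[(tert-butyldimethylsilyl)oxy]-3-oxo-2-[(2Z)-pent-2-en-1-yl]cyclopent-1-en-1-yl]octanoate | CC/C=C\CC1=C(CCCCCCCC(=O)OC)[C@@H](O[Si](C)(C)C(C)(C)C)[C@H](Br)C1=O | intermediate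
20 | methyl 8-[(4S,5R)-4-bromo-5-hydroxy-3-oxo-2-[(2Z)-pent-2-en-1-yl]cyclopent-1-en-1-yl]octanoate (CNP0306311.1) | CC/C=C\CC1=C(CCCCCCCC(=O)OC)[C@@H](O)[C@H](Br)C1=O | target

**Step count**
Total: 12 steps. Longest linear sequence: 10 steps (1, 2, 4, 5, 6, 8, 9, 10, 11, 12); steps 3 and 7 are side branches.

**Steps most likely to fail**

Step 9. E1cB loss of the C4 silyloxide from enolate 14 to a conjugated dienoate, or intermolecular Claisen reaction at the terminal methyl ester, may outpace ring closure. The fallback makes the C1 acyl acceptor more electrophilic so that closure should be complete at −78 °C. It sets out from acyl Meldrum's acid 3 and comes back to the route at keto ester 16. Heating 3 with 2,2,2-trifluoroethanol in toluene should give 11-methyl 1-(2,2,2-trifluoroethyl) 3-oxoundecanedioate F1. Alkylation with bromide 6 (K2CO3, acetone) should give 11-methyl 1-(2,2,2-trifluoroethyl) 3-oxo-2-[(2Z)-pent-2-en-1-yl]undecanedioate F2. Triflation as in step 5 should give the corresponding Z-enol triflate F3, and formylation as in step 6 the trifluoroethyl cis-formyl enoate F4. The aldol of step 8 with ketene acetal 12 should give the trifluoroethyl analogue of the precursor F5. LiN(SiMe3)2 in THF at −78 °C should then close C1–C5 with loss of trifluoroethoxide to give 16.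

Step 8. The catalyst may discriminate poorly between the faces of the fully substituted, ester-flanked enal 9. The fallback gives up catalyst control and resolves instead. It sets out from aldehyde 9 and ketene acetal 12 and comes back at 13. Achiral silylium catalysis (HN(SO2CF3)2, 1 mol%, CH2Cl2, −78 °C) should give, with the same direct silyl transfer, the racemic silyl ether F6. Preparative supercritical-fluid chromatography on a polysaccharide chiral stationary phase should separate 13 from its enantiomer, the (4R) silyl ether F7.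

Step 11. Keto acid 17 may lose CO2 before it is brominated, the enol released on decarboxylation may take up a second bromine, or C5 may not equilibrate fully. The fallback inverts the order of bromination and ester cleavage. It sets out from keto ester 16 and comes back at bromide 19. NBS with catalytic Mg(ClO4)2 in EtOAc at 0 °C should brominate the doubly activated C5 to give tert-butyl (1S,5R)-1-bromo-5-[(tert-butyldimethylsilyl)oxy]-4-(8-methoxy-8-oxooctyl)-2-oxo-3-[(2Z)-pent-2-en-1-yl]cyclopent-3-ene-1-carboxylate F8. CF3CO2H in CH2Cl2 should then cleave the tert-butyl ester; the α-bromo β-keto acid decarboxylates in the flask with no brominating agent left, and acid-catalysed enolisation should bring C5 to the trans bromide 19.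

**Further compounds**
F1 | step 9 | 11-methyl 1-(2,2,2-trifluoroethyl) 3-oxoundecanedioate | COC(=O)CCCCCCCC(=O)CC(=O)OCC(F)(F)F
F2 | step 9 | 11-methyl 1-(2,2,2-trifluoroethyl) 3-oxo-2-[(2Z)-pent-2-en-1-yl]undecanedioate | COC(=O)CCCCCCCC(=O)C(C/C=C\CC)C(=O)OCC(F)(F)F
F3 | step 9 | 11-methyl 1-(2,2,2-trifluoroethyl) (2Z)-2-[(2Z)-pent-2-en-1-yl]-3-[(trifluoromethanesulfonyl)oxy]undec-2-enedioate | FC(F)(F)COC(=O)/C(C/C=C\CC)=C(\OS(=O)(=O)C(F)(F)F)CCCCCCCC(=O)OC
F4 | step 9 | 11-methyl 1-(2,2,2-trifluoroethyl) (2Z)-3-formyl-2-[(2Z)-pent-2-en-1-yl]undec-2-enedioate | FC(F)(F)COC(=O)/C(C/C=C\CC)=C(\C=O)CCCCCCCC(=O)OC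
F5 | step 9 | 6-tert-butyl 1-(2,2,2-trifluoroethyl) (2Z,4S)-4-[(tert-butyldimethylsilyl)oxy]-3-(8-methoxy-8-oxooctyl)-2-[(2Z)-pent-2-en-1-yl]hex-2-enedioate | FC(F)(F)COC(=O)/C(C/C=C\CC)=C(\[C@@H](O[Si](C)(C)C(C)(C)C)CC(=O)OC(C)(C)C)CCCCCCCC(=O)OC
F6 | step 8 | racemic 6-tert-butyl 1-methyl (2Z)-4-[(tert-butyldimethylsilyl)oxy]-3-(8-methoxy-8-oxooctyl)-2-[(2Z)-pent-2-en-1-yl]hex-2-enedioate | COC(=O)/C(C/C=C\CC)=C(\C(O[Si](C)(C)C(C)(C)C)CC(=O)OC(C)(C)C)CCCCCCCC(=O)OC
F7 | step 8 | 6-tert-butyl 1-methyl (2Z,4R)-4-[(tert-butyldimethylsilyl)oxy]-3-(8-methoxy-8-oxooctyl)-2-[(2Z)-pent-2-en-1-yl]hex-2-enedioate (enantiomer of 13) | COC(=O)/C(C/C=C\CC)=C(\[C@H](O[Si](C)(C)C(C)(C)C)CC(=O)OC(C)(C)C)CCCCCCCC(=O)OC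
F8 | step 11 | tert-butyl (1S,5R)-1-bromo-5-[(tert-butyldimethylsilyl)oxy]-4-(8-methoxy-8-oxooctyl)-2-oxo-3-[(2Z)-pent-2-en-1-yl]cyclopent-3-ene-1-carboxylate | CC/C=C\CC1=C(CCCCCCCC(=O)OC)[C@@H](O[Si](C)(C)C(C)(C)C)[C@](C(=O)OC(C)(C)C)(Br)C1=O
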